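Assumptions: (i) atoms are labelled as they appear in the target SMILES (C1 = CH–OAc, C2, C3 = C(Me)OAc, C4, C5 = ring-fusion CH, C6, C7 = C=O, C8=C9, C10, C11, N12, C13–C15, C16 = quaternary C); (ii) the catalyst antipode in step 6 is chosen to give (16R)-12.

## Retrosynthetic overview

1. Target ⇐ N-Boc diol 16 (acetylation, Boc removal) ⇐ tricyclic bis-enone 12, by axial MeLi addition at C3 and silicon-tethered hydration of C1=C2 (cis-1,3-diol).
2. 12 ⇐ prochiral spiro-cyclohexadienone 11, by a catalytic desymmetrising intramolecular Michael addition (forms the cyclopentanone, sets C16 and C5).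
3. 11 ⇐ dienone 9, by ring-closing metathesis (azonine, C9=C10) and alkene conjugation.
4. 9 ⇐ phenol 5 + γ-silyl enone 8, by oxidative dearomatisation (forms the quaternary C16–C8 bond).
5. Ring order: benzene ring → cyclohexadienone → azonine → cyclopentanone.

## Route

Step 1
Reactants: 1 3-(4-hydroxyphenyl)propan-1-ol
Product: 2 4-(3-bromopropyl)phenol
Conditions: 48% aq HBr, toluene, 110 °C
Reagents that add atoms: hydrogen bromide (Br)
Why: SN2 substitution of the protonated primary alcohol by bromide; the phenol OH does not react.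

Step 2
Reactants: 2 4-(3-bromopropyl)phenol; 3 allylamine
Product: 5 tert-butyl allyl[3-(4-hydroxyphenyl)propyl]carbamate, via 4-[3-(allylamino)propyl]phenol 4 (not isolated)
Conditions: allylamine (10 equiv), MeCN, 40 °C; evaporate; Boc2O (1.05 equiv), NaHCO3, THF/H2O, 23 °C
Reagents that add atoms: di-tert-butyl dicarbonate (CC(C)(C)OC(=O)OC(=O)OC(C)(C)C)
Why: SN2 amination with excess primary amine (no dialkylation), then chemoselective N-acylation of the secondary amine over the phenol.

Step 3
Reactants: 6 allyltrimethylsilane; 7 methyl vinyl ketone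
Product: 8 (E)-5-(trimethylsilyl)pent-3-en-2-one
Conditions: Hoveyda–Grubbs II (2 mol %), CH2Cl2, 40 °C
Reagents that add atoms: none
Why: olefin cross-metathesis of an electron-rich allylsilane with an electron-poor enone is a selective, E-selective pairing.

Step 4
Reactants: 5 tert-butyl allyl[3-(4-hydroxyphenyl)propyl]carbamate; 8 (E)-5-(trimethylsilyl)pent-3-en-2-one
Product: 9 tert-butyl allyl{3-[4-oxo-1-(4-oxopent-1-en-3-yl)cyclohexa-2,5-dien-1-yl]propyl}carbamate (racemic at C8)
Conditions: PhI(OAc)2 (1.2 equiv), 8 (3 equiv), (CF3)2CHOH/CH2Cl2, −20 °C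
Reagents that add atoms: none
Why: Proposed new method: PhI(OAc)2 in HFIP oxidises the phenol to a para-quinoid phenoxonium ion that is trapped at C16 by the allylsilane 8 in an SE2' sense (the β-silyl cation forces bond formation at the carbon α to the acetyl group and leaves a vinyl group), the closest known reaction being the oxidative Hosomi–Sakurai dearomatisation of 4-alkylphenols with allyltrimethylsilane; the dienone ring is prochiral and C8 later becomes sp2.

Step 5
Reactants: 9 tert-butyl allyl{3-[4-oxo-1-(4-oxopent-1-en-3-yl)cyclohexa-2,5-dien-1-yl]propyl}carbamate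
Product: 10 tert-butyl (12Z)-14-acetyl-3-oxo-10-azaspiro[5.8]tetradeca-1,4,12-triene-10-carboxylate (racemic at C8)
Conditions: Grubbs II (10 mol %), 1,4-benzoquinone (20 mol %), CH2Cl2 (1 mM), 40 °C
Reagents that add atoms: none
Why: ring-closing metathesis of the N-allyl and C8-vinyl groups, helped by the quaternary spiro centre and the carbamate, gives the nine-membered ring, which holds only the Z alkene; benzoquinone suppresses Ru–H isomerisation of the β,γ-enone.

Step 6
Reactants: 10 tert-butyl (12Z)-14-acetyl-3-oxo-10-azaspiro[5.8]tetradeca-1,4,12-triene-10-carboxylate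
Product: 12 N-Boc tricyclic bis-enone (5S,16R), via conjugated spiro-enone 11 (not isolated)
Conditions: 1-(pyrrolidin-2-ylmethyl)pyrrolidine (20 mol %; the antipode that gives the (16R) product), TFA (20 mol %), THF, 23 °C
Reagents that add atoms: none
Why: the amine salt first moves the alkene into conjugation (the ring fixes C10 cis to C16), then a desymmetrising intramolecular Michael addition through the cross-conjugated 2-aminodiene (a secondary amine disfavours the linear dienamine at the fully substituted C8 by A(1,3) strain) joins C6 to one of the two enantiotopic enone arms, the five-membered tether enforcing the cis ring fusion at C5/C16 and the catalyst selecting the arm.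

Step 7
Reactants: 12 N-Boc tricyclic bis-enone (5S,16R)
Product: 13 N-Boc tertiary allylic alcohol (3S,5S,16R)
Conditions: MeLi (1.05 equiv), CeCl3, THF, −78 °C
Reagents that add atoms: methyllithium (C[Li])
Why: organocerium 1,2-addition goes to the unhindered cyclohexenone carbonyl C3 rather than the α-branched alkylidene-cyclopentanone C7, axially and anti to the cis-fused cyclopentane (from the face of C5–H), which places the C3 oxygen cis to C6/C8.

Step 8
Reactants: 13 N-Boc tertiary allylic alcohol (3S,5S,16R)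
Product: 16 N-Boc cis-1,3-diol (1S,3S,5S,16S), via dimethylsilyl ether 14 (not isolated), via cyclic siloxane 15 (not isolated)
Conditions: (HMe2Si)2NH, THF, 50 °C; Pt2(dvs)3 (2 mol %), toluene, 70 °C; 30% H2O2, KF, KHCO3, THF/MeOH, 23 °C
Reagents that add atoms: hydrogen peroxide (OO)
Why: Tamao intramolecular hydrosilylation (5-endo) delivers silicon from the C3 oxygen to C1 on the same face, the ring size fixing the regiochemistry, and Tamao–Fleming oxidation with retention gives the C1 alcohol cis to the C3 oxygen.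

Step 9
Reactants: 16 N-Boc cis-1,3-diol (1S,3S,5S,16S)
Product: 17 N-Boc diacetate (1S,3S,5S,16S)
Conditions: Ac2O, Et3N, DMAP, CH2Cl2, 40 °C
Reagents that add atoms: acetic anhydride (CC(=O)OC(C)=O)
Why: DMAP-catalysed acylation esterifies both the secondary and the tertiary alcohol without touching a stereocentre.

Step 10
Reactants: 17 N-Boc diacetate (1S,3S,5S,16S)
Product: 19 target amine diacetate CNP0120442.1, via trimethylsilyl carbamate 18 (not isolated)
Conditions: TMSOTf, 2,6-lutidine, CH2Cl2, 0 °C; MeOH; aq NaHCO3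
Reagents that add atoms: none
Why: silyl-triflate Boc cleavage (the silylated carbamate loses isobutene, then methanolysis and decarboxylation) frees the secondary amine under buffered conditions that spare the tertiary acetate and the enone.

## Compound list

1 | 3-(4-hydroxyphenyl)propan-1-ol | OCCCc1ccc(O)cc1 | starting material
2 | 4-(3-bromopropyl)phenol | BrCCCc1ccc(O)cc1 | intermediate
3 | allylamine | C=CCN | starting material
4 | 4-[3-(allylamino)propyl]phenol | C=CCNCCCc1ccc(O)cc1 | intermediate (not isolated)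
5 | tert-butyl allyl[3-(4-hydroxyphenyl)propyl]carbamate | C=CCN(CCCc1ccc(O)cc1)C(=O)OC(C)(C)C | intermediate
6 | allyltrimethylsilane | C=CC[Si](C)(C)C | starting material
7 | methyl vinyl ketone | CC(=O)C=C | starting material
8 | (E)-5-(trimethylsilyl)pent-3-en-2-one | CC(=O)/C=C/C[Si](C)(C)C | intermediate
9 | tert-butyl allyl{3-[4-oxo-1-(4-oxopent-1-en-3-yl)cyclohexa-2,5-dien-1-yl]propyl}carbamate (racemic at C8) | CC(=O)C(C=C)C1(CCCN(CC=C)C(=O)OC(C)(C)C)C=CC(=O)C=C1 | intermediate
10 | tert-butyl (12Z)-14-acetyl-3-oxo-10-azaspiro[5.8]tetradeca-1,4,12-triene-10-carboxylate (racemic at C8) | CC(=O)C1/C=C\CN(C(=O)OC(C)(C)C)CCCC12C=CC(=O)C=C2 | intermediate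
11 | tert-butyl (13E)-14-acetyl-3-oxo-10-azaspiro[5.8]tetradeca-1,4,13-triene-10-carboxylate | CC(=O)/C1=C/CCN(C(=O)OC(C)(C)C)CCCC12C=CC(=O)C=C2 | intermediate (not isolated)
12 | (5S,16R) N-Boc tricyclic bis-enone: cyclohex-1-en-3-one cis-fused at C5–C16 to cyclopentan-7-one, C8=C9 (E) in the N12-Boc azonine | C1=CC(=O)C[C@H]2CC(=O)/C3=C/CCN(C(=O)OC(C)(C)C)CCC[C@@]321 | intermediate
13 | (3S,5S,16R) tertiary allylic alcohol: as 12 with C3(CH3)(OH), OH cis to C6 and C8 | C1=C[C@@](C)(O)C[C@H]2CC(=O)/C3=C/CCN(C(=O)OC(C)(C)C)CCC[C@@]321 | intermediate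
14 | (3S,5S,16R) C3 dimethylsilyl ether of 13 | C1=C[C@@](C)(O[SiH](C)C)C[C@H]2CC(=O)/C3=C/CCN(C(=O)OC(C)(C)C)CCC[C@@]321 | intermediate (not isolated)
15 | (1S,3S,5S,16S) cyclic siloxane: O3–SiMe2–C1 bridge, cis-fused | C[Si]1(C)O[C@@]2(C)C[C@H]3CC(=O)/C4=C/CCN(C(=O)OC(C)(C)C)CCC[C@@]43[C@@H]1C2 | intermediate (not isolated)
16 | (1S,3S,5S,16S) N-Boc cis-1,3-diol | O[C@H]1C[C@@](C)(O)C[C@H]2CC(=O)/C3=C/CCN(C(=O)OC(C)(C)C)CCC[C@@]321 | intermediate
17 | (1S,3S,5S,16S) N-Boc diacetate | CC(=O)O[C@H]1C[C@@](C)(OC(C)=O)C[C@H]2CC(=O)/C3=C/CCN(C(=O)OC(C)(C)C)CCC[C@@]321 | intermediate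
18 | (1S,3S,5S,16S) N-(trimethylsilyloxycarbonyl) diacetate | CC(=O)O[C@H]1C[C@@](C)(OC(C)=O)C[C@H]2CC(=O)/C3=C/CCN(C(=O)O[Si](C)(C)C)CCC[C@@]321 | intermediate (not isolated)
19 | CNP0120442.1, (1S,3S,5S,16S,8E) amine diacetate | CC(=O)O[C@H]1C[C@@](C)(OC(C)=O)C[C@H]2CC(=O)/C3=C/CCNCCC[C@@]321 | target

## Step count and risks

Total steps: 10. Longest linear sequence: 9 steps (1 → 2 → 5 → 9 → 10 → 12 → 13 → 16 → 17 → 19); step 3 is a one-step side branch.

Step 4 (dearomatisation with an acceptor-substituted allylsilane) may fail because 8 is a weak nucleophile and can protodesilylate. The fallback sets out from 5 and 8 and returns at 10. Reduce 8 (NaBH4, CeCl3) to (E)-5-(trimethylsilyl)pent-3-en-2-ol F1 and silylate it (Et3SiCl, imidazole) to its triethylsilyl ether F2, an ordinary electron-rich γ-substituted allylsilane. Dearomatise 5 with F2 (PhI(OAc)2, HFIP) to the masked dienone F3, close the ring by metathesis to the spiro-azonine silyl ether F4, cleave the silyl ether (HF·pyridine) to the alcohol F5 and oxidise it (Dess–Martin periodinane) to 10.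

Step 6 (desymmetrising Michael addition) may fail through attack by the γ-carbon C10 instead of C6, or through low enantioselectivity. The fallback sets out from 10 and returns at 12. Conjugate 10 with Et3N and isolate 11, then deprotonate the acetyl CH3 kinetically with LDA in the presence of Me3SiCl (−78 °C) to give the 2-silyloxydiene F6, which fixes the nucleophilic site. A chiral disulfonimide (silylium Lewis acid) catalyst then effects an intramolecular Mukaiyama–Michael addition to the silyl dienol ether F7, and aqueous acid gives 12.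

Step 8 (tethered hydrosilylation) may fail because the C1=C2 alkene lies between two fully substituted carbons, and the peroxide oxidation may touch the enone. The fallback sets out from 13 and returns at 16. A Wacker-type oxidation (PdCl2, CuCl, O2, DMF/H2O), in which the allylic oxygen directs the carbonyl to the distal carbon C1, gives the β-hydroxy ketone F8. A Narasaka–Prasad syn reduction (Et2BOMe, NaBH4, −78 °C), with hydride entering anti to the cyclopentane, then gives 16.

## Further compounds

F1 | step 4 | (E)-5-(trimethylsilyl)pent-3-en-2-ol | CC(O)/C=C/C[Si](C)(C)C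
F2 | step 4 | triethyl{[(E)-5-(trimethylsilyl)pent-3-en-2-yl]oxy}silane | CC(O[Si](CC)(CC)CC)/C=C/C[Si](C)(C)C
F3 | step 4 | tert-butyl allyl[3-(4-oxo-1-{4-[(triethylsilyl)oxy]pent-1-en-3-yl}cyclohexa-2,5-dien-1-yl)propyl]carbamate | CC(O[Si](CC)(CC)CC)C(C=C)C1(CCCN(CC=C)C(=O)OC(C)(C)C)C=CC(=O)C=C1
F4 | step 4 | tert-butyl (12Z)-3-oxo-14-{1-[(triethylsilyl)oxy]ethyl}-10-azaspiro[5.8]tetradeca-1,4,12-triene-10-carboxylate | CC(O[Si](CC)(CC)CC)C1/C=C\CN(C(=O)OC(C)(C)C)CCCC12C=CC(=O)C=C2
F5 | step 4 | tert-butyl (12Z)-14-(1-hydroxyethyl)-3-oxo-10-azaspiro[5.8]tetradeca-1,4,12-triene-10-carboxylate | CC(O)C1/C=C\CN(C(=O)OC(C)(C)C)CCCC12C=CC(=O)C=C2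
F6 | step 6 | tert-butyl (13E)-3-oxo-14-{1-[(trimethylsilyl)oxy]vinyl}-10-azaspiro[5.8]tetradeca-1,4,13-triene-10-carboxylate | C=C(O[Si](C)(C)C)/C1=C/CCN(C(=O)OC(C)(C)C)CCCC12C=CC(=O)C=C2
F7 | step 6 | (5R,16S) C3 trimethylsilyl dienol ether of 12 | C1=CC(O[Si](C)(C)C)=C[C@H]2CC(=O)/C3=C/CCN(C(=O)OC(C)(C)C)CCC[C@@]321
F8 | step 8 | (3S,5S,16S) N-Boc 3-hydroxy-3-methyl-1,7-diketone | O=C1C[C@@](C)(O)C[C@H]2CC(=O)/C3=C/CCN(C(=O)OC(C)(C)C)CCC[C@@]321
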